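At 6.5 min, the last reading of Sunday's run, the target stands at 0.0588 M, and the last step added 0.00320 M.

common to all: catalyst 3.00 × 10⁻⁴ M

| charge | substrate | coupling partner | time |
|---|---|---|---|
| Sunday's | 0.150 M | 0.375 M |  |
| Monday's | 0.0750 M | 0.300 M |  |
| Friday's | 0.220 M | 0.375 M |  |
| Saturday's | 0.150 M | 0.375 M | 16 min |

| Sunday's run: time / min | Sunday's run: [target] / M | Monday's run: time / min | Monday's run: [target] / M | Friday's run: time / min | Friday's run: [target] / M |
|---|---|---|---|---|---|
| 1.3 | 0.0247 | 1.3 | 0.0159 | 1.3 | 0.0266 |
| 2.6 | 0.0414 | 2.6 | 0.0282 | 2.6 | 0.0436 |
| 3.9 | 0.0510 | 3.9 | 0.0339 | 3.9 | 0.0531 |
| 5.2 | 0.0556 | 5.2 | 0.0383 | 5.2 | 0.0584 |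
| 6.5 | 0.0588 | 6.5 | 0.0399 | 6.5 | 0.0628 |

(readings scatter by 8 × 10⁻⁴ M)

1. apparent order in [substrate] of the starting rate, round the charge of the Sunday's run (the rate where two percent of its substrate have turned into target) (one fixed amount of target, the same in the runs compared)
2. apparent order in [coupling partner] of the starting rate, round the charge of the Sunday's run (the rate where two percent of its substrate have turned into target)
3. target in the Saturday's run at 16 min, as a share of the substrate charged

- Overall: substrate + coupling partner -> target, with catalyst as catalyst.
- Constant volume, constant temperature.
- What is held in complexes is read along with the free species.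
- An order is taken over about fifteen percent of the charge, up and down.

*Has Sunday's flask used up its substrate?* No. Substrate is the limiting reagent by charge, yet 0.0912 M of it has not become target at that reading, so the curve is flattening with substrate still in the flask.

*Then what do you follow?* The fraction left, not the fraction made: the share of the final gain still to come. Let each step shrink by a constant factor; that fraction then falls as an exponential in time, and I call its rate the fade constant, 0.382 min⁻¹. Each last step alone carries a scatter of 0.00113 M, so I pool the first steps and the last steps of Sunday's, Monday's and Friday's runs and read this one value from their ratio.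

*And Saturday's flask?* It has Sunday's charge. At Sunday's last reading the fraction left is 8.33%, so Sunday's curve is heading for 0.0641 M. By 16 min the fraction left is 0.222%, which gives 42.7% of the substrate charged.

*Your pooled last steps are small. How bad is that?* They sum to 0.00920 M, with a scatter of 0.00196 M. Adding one such scatter to that sum lowers the fade constant to 0.345 min⁻¹ and moves my figure for Saturday's run at 16 min to 43.7%.

*The orders?* I take first readings as stand-ins for the rates, compared at one time and not at one amount. Friday's over Sunday's gives a substrate order of 0.193. Monday's over Sunday's, corrected with that order, gives a coupling-partner order of 1.37, a loose reading: the substrate order was read going up from Sunday's charge and is used here going down from it.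

The forecast gives a substrate order of 0.22, a coupling-partner order of 0.95 and 43% for Saturday's run, on the ground of “time-based catalyst death”, its partner order being lower than my 1.37.

Saturday's run gives 43.2% of the substrate charged, the orders round Sunday's charge are 0.15 in substrate and 1.0 in coupling partner, and Friday's rate over Sunday's, at one amount of target, is 1.1.

    catalyst + substrate + coupling partner → target + catalyst (10500 M⁻² min⁻¹)
    catalyst + substrate ⇌ idle catalyst-substrate complex, settled at all times (41.00 M⁻¹)
    coupling partner → lost reagent (0.3024 min⁻¹)

With the fade constant, Sunday's run should reach a quarter of its charge at 2.30 min, and it does so at 2.28 min. By the same reckoning Friday's run is heading for 0.0685 M, so at a quarter of its charge 19.7% of that gain is still to come, which the fade constant places at 4.25 min; Friday's run stands there at 4.32 min.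

The readings come from a simulation for an exercise, noise included.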